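The runs are simulated on assumed constants; the scatter is artificial.

I had to choose a charge. Four recipes stood open, with equal amounts, and they differed in what went in slowly. I wanted the one that gave most homo dimer, and I would run it next.

| flask | electrophile | nucleophile | free base | remark | time |
|---|---|---|---|---|---|
| south | 0.032 M | 0.0416 M | 0.064 M | run made earlier |  |
| north | 0.032 M | 0.0416 M | 0.090 M | run made earlier |  |
| south-east | 0.032 M | 0.0416 M | 0.14 M | run made earlier |  |
| east | 0.032 M | 0.021 M | 0.064 M | run made earlier |  |
| ash | 0.032 M (fed, over 25 h) | 0.0416 M | 0.0640 M | all else is in the flask from the start; the feed brings no volume worth counting | 40 h |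
| maple | 0.032 M | 0.0416 M (fed, over 6.0 h) | 0.0640 M | all else is in the flask from the start; the feed brings no volume worth counting | 40 h |
| cedar | 0.032 M | 0.0416 M | 0.0640 M | everything together at the start | 40 h |
| oak | 0.032 M | 0.0416 M (fed, over 25 h) | 0.0640 M | all else is in the flask from the start; the feed brings no volume worth counting | 40 h |

- south (time / h: homo dimer / %, target / %): 6.00: 25.0, 7.1; 12.0: 37.4, 11.3; 20.0: 47.0, 13.9; 25.0: 50.9, 14.6
- north (time / h: homo dimer / %, target / %): 2.50: 13.1, 3.2; 6.00: 24.9, 7.0; 15.0: 40.9, 11.6; 30.0: 53.0, 15.6
- south-east (time / h: homo dimer / %, target / %): 4.00: 18.1, 5.5; 12.0: 37.7, 10.4; 20.0: 47.2, 13.4; 30.0: 53.9, 15.2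
- east (time / h: homo dimer / %, target / %): 8.00: 31.3, 4.3; 15.0: 45.0, 6.6; 25.0: 54.7, 7.9; 30.0: 58.2, 7.7

(scatter of a reading: 0.3 percentage points)

- percentages count the electrophile that a species holds: one homo dimer counts as two
- a reading or a percentage of target counts all its forms, free or not

1. the flask that comes out highest in amount of homo dimer, in percent of the electrophile charged, or "all alike" when all lie within 1.5 percentage points (ash / maple / cedar / oak / all alike)
2. homo dimer at the end, in percent of the electrophile charged, ash
3. homo dimer at the end, in percent of the electrophile charged, maple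
4. homo dimer at the end, in percent of the electrophile charged, cedar
5. homo dimer at the end, in percent of the electrophile charged, oak

The electrophile was the limiting reagent, at 0.032 M against 0.0416 M of nucleophile, so I wrote its balance. In the south run at 25.0 h, homo dimer held 50.9% and target 14.6%, which left 34.5% unread. Free base did not steer the split: at 6.00 h, homo dimer read 25.0% with 0.064 M of free base and 24.9% with 0.090 M. Nucleophile did, so I used one number, the selectivity factor σ, the target made per homo dimer per unit [nucleophile]. South gave 6.90 M⁻¹, and east, with 0.021 M of nucleophile, gave 6.88 M⁻¹.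

I took the share of spent electrophile that becomes homo dimer as one over one plus σ[nucleophile]. With [nucleophile] held at the full charge, my estimate for cedar, that was 77.7%. For oak I took the mean [nucleophile] as 0.0208 M, half the charge, which gave 87.5%. The south balance, read as second order, gave 0.0759 h⁻¹ and so 24.8% unread at 40 h. I assumed both flasks spent the same amount. That made cedar 58.5% and oak 65.8%, so I chose oak.

The forecast also named oak: 65% for oak (62% to 68%), 60% for maple, 58% for cedar and 49.5% for ash, on the ground that “Late nucleophile removes target's competition early”. My oak figure stood above its number.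

Oak came out highest, at 64.3%, against 59.3% for maple, 56.9% for cedar and 45.5% for ash.

    nucleophile + acid set free ⇌ protonated nucleophile, settled at all times (K = 2700 M⁻¹)
    nucleophile + target ⇌ idle adduct, settled at all times (K = 21.0 M⁻¹)
    electrophile + nucleophile → acid set free + target (k = 0.00630 M⁻¹ min⁻¹)
    target → over-reaction product (k = 3.40 × 10⁻⁴ min⁻¹)
    acid set free + free base ⇌ salt of the base, settled at all times (K = 36.0 M⁻¹)
    2 electrophile → homo dimer (k = 0.0160 M⁻¹ min⁻¹)

Oak led maple by 5 percentage points, and oak's own figure moved by 5 points with electrophile at 0.0258 M or 0.0402 M. Oak's mean [nucleophile] over the first 25 h was 0.0183 M, less than the 0.0208 M I had taken, so σ gave 0.126 target per homo dimer for those hours in oak. In the neighbour of ash with 0.017 M of nucleophile, σ gave 0.117 at that charge, and at 40.0 h that flask held 6.77% target against 52.5% homo dimer, a ratio of 0.129.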